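**Strategy**

The flavone is disconnected at the C4a–C5 bond of ring A, so that ring A is grown onto a preformed ring C. The feature exploited is the hydroquinone monoether pattern of ring A: the free C5 hydroxyl sits para to the C8 methoxy group, with C6–H and the C7 methoxy group between them. Heating a 4-alkenyl-3,4-dimethoxycyclobutenone opens it to a dienylketene whose 6π closure builds ring A in one operation, with all four oxygens differentiated by the mechanism. The substrate is a cis-2-aryl-4-silyloxy-3,4-dihydro-2H-pyran carrying the cyclobutenone at C6 (the future C8a), made from a hetero-Diels–Alder pyranone and methyl semisquarate.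

Key step: step 6

Remark: the target is achiral, so every chiral intermediate is carried as a racemate (SMILES show one enantiomer), and the cyclobutenone adduct of step 5 is used as the mixture of its two epimers.

**Route**

Step 1
Reactants: 1 2,6-dimethoxybenzaldehyde; 2 (E)-1-methoxy-3-(trimethylsilyloxy)buta-1,3-diene
Product: 4 2-(2,6-dimethoxyphenyl)-2,3-dihydro-4H-pyran-4-one (racemic), via silyl enol ether cycloadduct 3 (not isolated)
Conditions: ZnCl2 (20 mol %), THF, rt; then TFA (cat.), CH2Cl2, 0 °C; aq NaHCO3
Reagents that add atoms: none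
Why: Hetero-Diels–Alder reaction: under ZnCl2 catalysis the electron-rich diene adds across the aldehyde C=O with its CH2 terminus bonding to the carbonyl carbon, and acid then expels methanol and the silyl group from cycloadduct 3 to unveil the dihydropyranone, whose only stereocentre (C2) forms as a racemate.

Step 2
Reactants: 4 2-(2,6-dimethoxyphenyl)-2,3-dihydro-4H-pyran-4-one
Product: 5 cis-2-(2,6-dimethoxyphenyl)-3,4-dihydro-2H-pyran-4-ol (racemic)
Conditions: NaBH4, CeCl3·7H2O, MeOH, −78 → −20 °C; neutral work-up
Reagents that add atoms: none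
Why: Luche reduction: the cerium-activated borohydride reduces the enone carbonyl in 1,2-fashion and delivers hydride axially to the half-chair that holds the bulky aryl group pseudo-equatorial, so the new C4 hydroxyl should end up pseudo-equatorial and cis to the aryl group (substrate control).

Step 3
Reactants: 5 cis-2-(2,6-dimethoxyphenyl)-3,4-dihydro-2H-pyran-4-ol
Product: 6 cis-4-(tert-butyldimethylsilyloxy)-2-(2,6-dimethoxyphenyl)-3,4-dihydro-2H-pyran (racemic)
Conditions: TBSCl, imidazole, DMF, 0 °C → rt
Reagents that add atoms: tert-butyldimethylsilyl chloride (TBSCl), CC(C)(C)[Si](C)(C)Cl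
Why: Silyl ether formation with TBSCl and imidazole proceeds under basic conditions that leave the acid-sensitive allylic enol ether and both stereocentres untouched, and the silyl ether withstands the organolithium base of step 5.

Step 4
Reactants: 7 dimethyl squarate
Product: 9 3-methoxycyclobut-3-ene-1,2-dione (methyl semisquarate), via hydroxycyclobutenone 8 (not isolated)
Conditions: LiAlH(OtBu)3 (1.05 equiv), THF, −78 → −20 °C; then 6 M aq HCl, 0 °C → rt
Reagents that add atoms: water, O
Why: Mono-reduction of a squarate ester with a hindered hydride followed by acid-induced allylic transposition: ionisation of the carbinol of 8 gives a methoxy-stabilised cation that water captures at the neighbouring carbon, and loss of methanol leaves the semisquarate, a conversion established for dialkyl squarates.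

Step 5
Reactants: 6 cis-4-(tert-butyldimethylsilyloxy)-2-(2,6-dimethoxyphenyl)-3,4-dihydro-2H-pyran; 9 3-methoxycyclobut-3-ene-1,2-dione
Product: 12 4-[cis-4-(tert-butyldimethylsilyloxy)-2-(2,6-dimethoxyphenyl)-3,4-dihydro-2H-pyran-6-yl]-3,4-dimethoxycyclobut-2-en-1-one (racemic; both epimers at the cyclobutenone carbon), via 6-lithiodihydropyran 10 (not isolated), via lithium alkoxide adduct 11 (not isolated)
Conditions: t-BuLi (1.2 equiv), THF, −78 → 0 °C; then cannulated into 9 (1.3 equiv), THF, −78 °C; then MeOTf (2 equiv), −78 → 0 °C
Reagents that add atoms: methyl trifluoromethanesulfonate (MeOTf), COS(=O)(=O)C(F)(F)F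
Why: Kinetic α-lithiation of a cyclic enol ether at the vinylic C–H next to oxygen (C6 of the pyran, the future C8a), 1,2-addition of the alkenyllithium to the ketone-like carbonyl of 9 (the one flanked by the methoxy-bearing carbon, the other being deactivated as a vinylogous ester) and O-methylation of the lithium alkoxide with MeOTf; the new quaternary centre forms without control, which is harmless because step 6 destroys it.

Step 6
Reactants: 12 4-[cis-4-(tert-butyldimethylsilyloxy)-2-(2,6-dimethoxyphenyl)-3,4-dihydro-2H-pyran-6-yl]-3,4-dimethoxycyclobut-2-en-1-one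
Product: 15 cis-4-(tert-butyldimethylsilyloxy)-2-(2,6-dimethoxyphenyl)-7,8-dimethoxychroman-5-ol (racemic), via (Z)-dienylketene 13 (not isolated), via cyclohexadienone 14 (not isolated)
Conditions: toluene (degassed, 0.02 M), 110 °C, Ar
Reagents that add atoms: none
Why: Heating cleaves the bond between the carbonyl carbon and the quaternary carbon of the cyclobutenone in a 4π conrotatory electrocyclic opening in which the donor 4-methoxy group rotates outward and the dihydropyranyl group inward, so that (Z)-dienylketene 13 holds its ketene carbon next to the enol ether carbon C5 of the pyran. A thermal 6π disrotatory electrocyclisation then joins the ketene carbon (future C5) to that carbon (future C4a), closing the six-membered carbocycle (ring A) as cyclohexadienone 14, which tautomerises irreversibly to phenol 15. The closest known reaction type is the thermal ring expansion of 4-alkenyl- and 4-aryl-4-alkoxycyclobutenones to hydroquinone monoethers, including cases with oxygen-substituted alkenyl groups. No stereocentre is created, since the cyclobutenone carbon and the transient C4a centre both become sp2, which is why both epimers of 12 should converge, and the cis C2/C4 relationship is not touched. The selectivity needed is torquoselectivity and differentiation of the para oxygens, both secured by the substrate: the ketene oxygen can only become the free C5 hydroxyl and the methylated carbinol oxygen the C8 methoxy group, while C6–H and the C7 methoxy group were placed by the regioselective carbonyl addition of step 5. High dilution, exclusion of air and the absence of nucleophiles should keep the ketene on the cyclisation path and protect the electron-rich phenol.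

Step 7
Reactants: 15 cis-4-(tert-butyldimethylsilyloxy)-2-(2,6-dimethoxyphenyl)-7,8-dimethoxychroman-5-ol
Product: 16 cis-2-(2,6-dimethoxyphenyl)-7,8-dimethoxychromane-4,5-diol (racemic)
Conditions: Bu4NF (1.5 equiv), AcOH (1.5 equiv), THF, 0 °C → rt, Ar; product used without delay
Reagents that add atoms: none
Why: Fluoride-induced silyl ether cleavage, in which buffering with acetic acid keeps the electron-rich phenol protonated (its phenoxide would be air-sensitive) and neither stereocentre is affected.

Step 8
Reactants: 16 cis-2-(2,6-dimethoxyphenyl)-7,8-dimethoxychromane-4,5-diol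
Product: 18 altisin (2-(2,6-dimethoxyphenyl)-5-hydroxy-7,8-dimethoxy-4H-chromen-4-one), via flavanone 17 (not isolated)
Conditions: DDQ (1.1 equiv), 1,4-dioxane, rt; then DDQ (1.5 equiv), reflux
Reagents that add atoms: none
Why: DDQ oxidation of a benzylic alcohol activated by ortho-hydroxy and para-methoxy donors (hydride abstraction at C4) should give the chelated 5-hydroxyflavanone 17, which further DDQ dehydrogenates across C2–C3 on heating under neutral conditions, so that base-induced ring opening to the chalcone is avoided and both stereocentres disappear.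

**Compound list**

1 | 2,6-dimethoxybenzaldehyde | COc1cccc(OC)c1C=O | starting material
2 | (E)-1-methoxy-3-(trimethylsilyloxy)buta-1,3-diene | CO/C=C/C(=C)O[Si](C)(C)C | starting material
3 | 2-(2,6-dimethoxyphenyl)-6-methoxy-4-(trimethylsilyloxy)-3,6-dihydro-2H-pyran (racemic, mixture of C2/C6 diastereomers, not isolated) | COC1C=C(O[Si](C)(C)C)CC(O1)c1c(OC)cccc1OC | intermediate
4 | 2-(2,6-dimethoxyphenyl)-2,3-dihydro-4H-pyran-4-one (racemic, one enantiomer drawn) | COc1cccc(OC)c1[C@@H]1CC(=O)C=CO1 | intermediate
5 | cis-2-(2,6-dimethoxyphenyl)-3,4-dihydro-2H-pyran-4-ol (racemic, one enantiomer drawn) | COc1cccc(OC)c1[C@@H]1C[C@H](O)C=CO1 | intermediate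
6 | cis-4-(tert-butyldimethylsilyloxy)-2-(2,6-dimethoxyphenyl)-3,4-dihydro-2H-pyran (racemic, one enantiomer drawn) | COc1cccc(OC)c1[C@@H]1C[C@H](O[Si](C)(C)C(C)(C)C)C=CO1 | intermediate
7 | dimethyl squarate (3,4-dimethoxycyclobut-3-ene-1,2-dione) | COC1=C(OC)C(=O)C1=O | starting material
8 | 4-hydroxy-2,3-dimethoxycyclobut-2-en-1-one (racemic, not isolated) | COC1=C(OC)C(O)C1=O | intermediate
9 | 3-methoxycyclobut-3-ene-1,2-dione (methyl semisquarate) | COC1=CC(=O)C1=O | intermediate
10 | [cis-4-(tert-butyldimethylsilyloxy)-2-(2,6-dimethoxyphenyl)-3,4-dihydro-2H-pyran-6-yl]lithium (racemic, not isolated) | COc1cccc(OC)c1[C@@H]1C[C@H](O[Si](C)(C)C(C)(C)C)C=C([Li])O1 | intermediate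
11 | lithium 1-[cis-4-(tert-butyldimethylsilyloxy)-2-(2,6-dimethoxyphenyl)-3,4-dihydro-2H-pyran-6-yl]-2-methoxy-4-oxocyclobut-2-en-1-olate (both epimers, not isolated) | COc1cccc(OC)c1[C@@H]1C[C@H](O[Si](C)(C)C(C)(C)C)C=C(O1)C1(O[Li])C(=O)C=C1OC | intermediate
12 | 4-[cis-4-(tert-butyldimethylsilyloxy)-2-(2,6-dimethoxyphenyl)-3,4-dihydro-2H-pyran-6-yl]-3,4-dimethoxycyclobut-2-en-1-one (racemic, one enantiomer drawn, both epimers at the cyclobutenone carbon) | COc1cccc(OC)c1[C@@H]1C[C@H](O[Si](C)(C)C(C)(C)C)C=C(O1)C1(OC)C(=O)C=C1OC | intermediate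
13 | (Z)-4-[cis-4-(tert-butyldimethylsilyloxy)-2-(2,6-dimethoxyphenyl)-3,4-dihydro-2H-pyran-6-yl]-3,4-dimethoxybuta-1,3-dien-1-one (dienylketene, not isolated) | COc1cccc(OC)c1[C@@H]1C[C@H](O[Si](C)(C)C(C)(C)C)C=C(O1)\C(OC)=C(OC)/C=C=O | intermediate
14 | cis-4-(tert-butyldimethylsilyloxy)-2-(2,6-dimethoxyphenyl)-7,8-dimethoxy-2,3,4,4a-tetrahydro-5H-chromen-5-one (C4a epimers, not isolated) | COc1cccc(OC)c1[C@@H]1C[C@H](O[Si](C)(C)C(C)(C)C)C2C(=O)C=C(OC)C(OC)=C2O1 | intermediate
15 | cis-4-(tert-butyldimethylsilyloxy)-2-(2,6-dimethoxyphenyl)-7,8-dimethoxychroman-5-ol (racemic, one enantiomer drawn) | COc1cccc(OC)c1[C@@H]1C[C@H](O[Si](C)(C)C(C)(C)C)c2c(O)cc(OC)c(OC)c2O1 | intermediate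
16 | cis-2-(2,6-dimethoxyphenyl)-7,8-dimethoxychromane-4,5-diol (racemic, one enantiomer drawn) | COc1cccc(OC)c1[C@@H]1C[C@H](O)c2c(O)cc(OC)c(OC)c2O1 | intermediate
17 | 2-(2,6-dimethoxyphenyl)-5-hydroxy-7,8-dimethoxychroman-4-one (racemic, one enantiomer drawn, not isolated) | COc1cccc(OC)c1[C@@H]1CC(=O)c2c(O)cc(OC)c(OC)c2O1 | intermediate
18 | altisin, 2-(2,6-dimethoxyphenyl)-5-hydroxy-7,8-dimethoxy-4H-chromen-4-one | COc1cccc(OC)c1-c1cc(=O)c2c(O)cc(OC)c(OC)c2o1 | target

**Step count and risks**

Total step count: 8. Longest linear sequence: 7 steps (steps 1, 2, 3, 5, 6, 7, 8); step 4 is a one-step branch.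

Steps most likely to fail:

Step 5. The t-BuLi metalation may not be selective for the vinylic C6–H: competing deprotonation at the benzylic C2–H, at an aryl C–H ortho to a methoxy group or at a silyl methyl group would erode formation of the C8a–cyclobutenone bond. Fallback, from 6 back to 12: the C8a carbanion is generated as a sulfone-stabilised anion instead of by vinylic deprotonation. Benzenesulfinic acid (CH2Cl2, rt) should add across the enol ether of 6 to give 4-(tert-butyldimethylsilyloxy)-2-(2,6-dimethoxyphenyl)-6-(phenylsulfonyl)tetrahydro-2H-pyran F1. n-BuLi (THF, −78 °C) removes the proton next to the sulfone, which is far more acidic than any competing C–H. The anion is added to 9 and the alkoxide is capped with MeOTf to give 4-[4-(tert-butyldimethylsilyloxy)-6-(2,6-dimethoxyphenyl)-2-(phenylsulfonyl)tetrahydro-2H-pyran-2-yl]-3,4-dimethoxycyclobut-2-en-1-one F2. Elimination of benzenesulfinic acid toward the ring CH2 (MgBr2·OEt2, Et3N, or gentle warming with Et3N) then gives the enol ether 12.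

Step 6. The newly formed ortho-hydroxybenzylic silyl ether may lose silanol at the reaction temperature (ortho-quinone methide formation), or the ketene may be intercepted before it cyclises. Fallback, from 12 back to 17: the C4 oxygen is taken to the ketone level before ring A is made, so the ring expansion delivers a chelated, non-ionisable 5-hydroxyflavanone. Desilylation of 12 (Bu4NF, AcOH, THF) should give 4-[cis-2-(2,6-dimethoxyphenyl)-4-hydroxy-3,4-dihydro-2H-pyran-6-yl]-3,4-dimethoxycyclobut-2-en-1-one F3. Allylic oxidation with MnO2 (CH2Cl2, rt) gives 2-(2,6-dimethoxyphenyl)-6-(1,2-dimethoxy-4-oxocyclobut-2-en-1-yl)-2,3-dihydro-4H-pyran-4-one F4. Heating F4 in degassed toluene at 110 °C should give flavanone 17 directly, which enters the reflux stage of step 8.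

Step 8. DDQ may over-oxidise the electron-rich ring A (quinone formation from the hydroquinone monoether) before or instead of hydride abstraction at C4, or the dehydrogenation may stall at the flavanone. Fallback, from 16 back to 18: the two oxidations are separated and run by different mechanisms. Activated MnO2 (CH2Cl2, rt) oxidises the benzylic alcohol of 16 to flavanone 17, which is isolated. I2 (cat.) in DMSO at 120 °C then dehydrogenates 17 by α-iodination and elimination to give 18. This fallback passes only through listed compounds (F0).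

**Further compounds**

F1 | step 5 | 4-(tert-butyldimethylsilyloxy)-2-(2,6-dimethoxyphenyl)-6-(phenylsulfonyl)tetrahydro-2H-pyran (racemic, 2,4-cis, mixture at C6) | COc1cccc(OC)c1[C@@H]1C[C@H](O[Si](C)(C)C(C)(C)C)CC(O1)S(=O)(=O)c1ccccc1
F2 | step 5 | 4-[4-(tert-butyldimethylsilyloxy)-6-(2,6-dimethoxyphenyl)-2-(phenylsulfonyl)tetrahydro-2H-pyran-2-yl]-3,4-dimethoxycyclobut-2-en-1-one (racemic, 4,6-cis on the pyran, other centres mixed) | COc1cccc(OC)c1[C@@H]1C[C@H](O[Si](C)(C)C(C)(C)C)CC(O1)(S(=O)(=O)c1ccccc1)C1(OC)C(=O)C=C1OC
F3 | step 6 | 4-[cis-2-(2,6-dimethoxyphenyl)-4-hydroxy-3,4-dihydro-2H-pyran-6-yl]-3,4-dimethoxycyclobut-2-en-1-one (racemic, both epimers at the cyclobutenone carbon) | COc1cccc(OC)c1[C@@H]1C[C@H](O)C=C(O1)C1(OC)C(=O)C=C1OC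
F4 | step 6 | 2-(2,6-dimethoxyphenyl)-6-(1,2-dimethoxy-4-oxocyclobut-2-en-1-yl)-2,3-dihydro-4H-pyran-4-one (racemic, both epimers at the cyclobutenone carbon) | COc1cccc(OC)c1[C@@H]1CC(=O)C=C(O1)C1(OC)C(=O)C=C1OC
F0 | step 8 | none | none
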